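## Structural features

The target is a eudesmane: ring A (C1–C5, C10) and ring B (C5–C10) share the C5–C10 bond and are trans-fused, with the C5 hydroperoxide on the α face and the C10 methyl on the β face. Ring A carries an equatorial 3β-isobutyrate and an exocyclic C4=C15 methylene. Ring B carries a methyl acrylate unit (C11–C13) on C7 and an axial 8β-acetate. Of the five stereocentres (3S,5S,7R,8R,10R), C5 and C10 are adjacent at the ring fusion, C7 and C8 are adjacent and cis, and C3 sits next to the C4 methylene. The fragile groups are the tertiary allylic hydroperoxide (reduction, acid, base), the acrylate (Michael acceptor) and three different esters; a free 8β-hydroxyl closes a cis γ-lactone onto C12. The real difficulties are the quaternary C10 and its relation to the remote C7, the late face- and site-selective C5–O bond, and telling the three acyl groups apart. The C5–OOH/C4(15) pair is the ene signature of a C4=C5 alkene, and behind that alkene stands a 3-oxygenated ring A. The key step uses this: the C3–O/C3=C4 enol ether of ring A is the footprint of a 2-silyloxydiene C2–C5, C1=C10 is the dienophile and C6–C9 the tether, so one cycloaddition of an acyclic chain holding only C7 builds both rings and sets C5 and C10.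

## Logic of the disconnections

32 to 31: the C5–O bond (with the C15–H shift) is cut. This removes the most fragile group and the C5 stereocentre. The forward step must attack the α face of C4=C5 and take a hydrogen from C15.

31 to 29 through 30: the two acyl C–O bonds at C8 and C3 are cut. This leaves a diol whose hydroxyls differ strongly in hindrance. The forward steps must acylate the equatorial allylic C3–OH first and the axial C8–OH second.

29 to 26: the C12–O(C8) lactone bond is re-formed and C13 is masked as a dimethylaminomethyl group. The cis lactone is the natural resting state of the 8β-oxygen/C12 pair and the amine hides the Michael acceptor. The forward step must open the lactone and esterify without acid.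

26 to 24: the C11–C13 bond is cut. The forward step is an aminomethylation of the lactone enolate, at a stage where no ketone is present.

24 to 22: the C3–H and C8–H bonds and the lactone C–O bond are cut. Two carbonyls are reduced in one operation. The forward step must deliver hydride to the α face at both C3 and C8.

22 to 20 through 21: the C8 ketal is restored and the C4=C5 unsaturation is removed. The enol ether of 20 fixes where the enone forms, which free enolization of a trans-fused 3-ketone would not do reliably.

20 to 19: the C1–H bond replaces C1–S. The sulfonyl group is only an activating group and its stereocentre is lost here.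

19 to 18: the C1–C2 and C5–C10 bonds are cut. Both rings and three stereocentres are removed, leaving an acyclic triene with one stereocentre. The forward step needs endo orientation and control of the diene face by C7.

18 to 17 to 15 and 16: the O–Si bond and the C4=C5 bond are cut. The forward steps are a kinetic silylation at C2 and an E-selective olefination.

15 to 14 to 12: C5 is taken back to the amide oxidation level and the C1–S bond is cut. C5 is kept as an amide until here so that the sulfonyl group is introduced on a molecule with a single alkene. The forward steps are a chemoselective amide reduction and an E-selective sulfonylation.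

12 to 11 to 8 and 9: the ketal and the C8–C9 bond are cut. The forward steps must add a 2-methylallyl unit to the C8 acyl group without touching ester or amide and must not let the alkene move into conjugation.

8 to 6 to 3 and 4, and 3 to 1 and 2: the auxiliary and the C6–C7 bond are cut. This leads to commercial pieces. The forward alkylation must set C7 as R.

## Other disconnections considered

Alternative 1: The cut is C6–C7. The allylic bromide A1, treated with Bu3SnH, would give a C6 radical that adds to C7 of the butenolide and then expels the phenylthio radical to give A2. In its favour, ring B, the C7 centre (cis to the C8 oxygen through the tether) and the C11(13) methylene arise in one step, and A2 already holds the methylene lactone that the chosen plan reaches only in steps 14 to 16. On the end game after ring formation the alternative is the better. Against it, C8 and C10 of A1 lie 1,3 across an acyclic CH2 and must be set independently before the key step, whereas the chosen plan derives C5 and C10 from C7 alone. The C6 radical is delocalised toward C4 and is a vinylogous acyl radical, so its addition to an electron-poor butenolide is poorly matched in polarity. Stoichiometric tin is needed. Opening the methylene lactone of A2 would expose the acrylate to hydroxide. Both plans close ring B through a six-membered transition state, and the overall step count would be comparable.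

Alternative 2: The cut is C9–C10. Anodic oxidation of phenol A3 in methanol would give a phenoxonium ion that the enol ether carbon C9 attacks at C10, giving the dienone ketal A4. In its favour, ring A with its C3 oxygen, C4 methyl and C10 methyl comes from a cheap arene, and no sulfone has to be put in or taken out and no dehydrogenation is needed. Up to the bicyclic enone this is the better plan on step economy. The bond formation is also matched in polarity, which the tether-enforced orientation of the chosen cycloaddition is not; this too is a point for the alternative. Against it, C10 is created by attack on a flat cation with only C7 to direct it. This is the same chair argument as in the chosen plan, so the two are equal on that point. The enol ether may oxidise before the phenol, and ortho attack or capture by methanol at C10 can compete. The extra C1=C2 alkene would need a selective hydrogenation. After that and ketal hydrolysis A4 would meet the chosen route at 22, so the end game is identical.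

Alternative 3: The cut is C5–C10 of the decalin, made transannularly. Protonation of the germacradiene A5 at C1 would let C4=C5 attack C10, and loss of the C5 proton would give A6, which is the same compound as 31. In its favour, it is biomimetic and would arrive one step from the target with all oxygens in place; if A5 were at hand, this would be the better plan on step economy. Against it, A5 is a ten-membered E,E-diene with three stereocentres and three esters, which is harder to make than the target, and such dienes undergo Cope rearrangement. Under acid the allylic 3-isobutyrate can ionise, and the proton can be lost toward C3 or C15 as well as C5. C10 would be set by the ring conformer population, not by a defined transition state. The last step, the ene reaction, is shared with the chosen plan.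

Key step: step 10

## Remarks before the steps

- Eudesmane numbering (C1–C15) is used for the bicyclic compounds and for the acyclic chain they come from; β is the face of the C10 methyl.
- Assumption: 1, 2, 4, 9 and 16 are commercial.
- Structures 18 and 19 were checked against 32. The E sulfone corresponds to cis 1β-sulfonyl and 10β-methyl groups, the 5α-H gives the trans fusion, and R at C7 is the 7β arm. Constitution and configuration are consistent and are used unchanged.
- The changes concern the sequence around 18 and 19. C5 is carried as an amide so that only one alkene is present when the sulfonyl group is introduced. The enol ether of the cycloadduct is oxidised directly and not hydrolysed. C13 is introduced on a lactone that has no ketone.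

## Steps

Step 1
Reactants: 1 (R)-4-benzyloxazolidin-2-one; 2 methyl 4-chloro-4-oxobutanoate
Product: 3 methyl 4-[(4R)-4-benzyl-2-oxooxazolidin-3-yl]-4-oxobutanoate
Conditions: Et3N, DMAP (cat.), CH2Cl2, 0 °C to rt
Reagents that add atoms: none
Why: N-acylation of the oxazolidinone by the acid chloride (nucleophilic acyl substitution with DMAP catalysis); no stereocentre is touched.

Step 2
Reactants: 3 methyl 4-[(4R)-4-benzyl-2-oxooxazolidin-3-yl]-4-oxobutanoate; 4 2-bromo-N-methoxy-N-methylacetamide
Product: 6 methyl (3R)-3-{[(4R)-4-benzyl-2-oxooxazolidin-3-yl]carbonyl}-5-[methoxy(methyl)amino]-5-oxopentanoate, via sodium Z-enolate 5 (not isolated)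
Conditions: NaN(SiMe3)2, THF, −78 °C; then 4, −78 to −30 °C
Reagents that add atoms: none
Why: Evans asymmetric alkylation: the imide α-CH2 is the most acidic site, and the chelated Z-enolate 5 is alkylated by the activated α-bromo amide on the face away from the benzyl group. With the R auxiliary this should set C7 as R.

Step 3
Reactants: 6 methyl (3R)-3-{[(4R)-4-benzyl-2-oxooxazolidin-3-yl]carbonyl}-5-[methoxy(methyl)amino]-5-oxopentanoate
Product: 8 (2R)-2-(2-methoxy-2-oxoethyl)-4-[methoxy(methyl)amino]-4-oxobutanoic acid, via lithium peroxycarboxylate 7 (not isolated)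
Conditions: LiOH, H2O2, THF/H2O, 0 °C; then Na2SO3 (aq); HCl to pH 3
Reagents that add atoms: hydrogen peroxide, OO
Why: Hydroperoxide cleavage of the exocyclic imide carbonyl (nucleophilic acyl substitution); the methyl ester and the N-methoxy amide react much more slowly at 0 °C. Sulfite reduces 7 and the auxiliary is recovered.

Step 4
Reactants: 8 (2R)-2-(2-methoxy-2-oxoethyl)-4-[methoxy(methyl)amino]-4-oxobutanoic acid; 9 trimethyl(2-methylprop-2-en-1-yl)silane
Product: 11 methyl (3R)-3-{2-[methoxy(methyl)amino]-2-oxoethyl}-6-methyl-4-oxohept-6-enoate, via acid chloride 10 (not isolated)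
Conditions: 1-chloro-N,N,2-trimethylprop-1-en-1-amine, CH2Cl2, 0 °C; then 9, TiCl4, CH2Cl2, −78 °C
Reagents that add atoms: none
Why: Neutral acid chloride formation spares the amide, and Lewis-acid-promoted acylation of the allylsilane with allylic transposition (SE2′) gives the β,γ-unsaturated ketone. Ester and amide do not react with the silane, and the low temperature should prevent conjugation and C7 epimerisation.

Step 5
Reactants: 11 methyl (3R)-3-{2-[methoxy(methyl)amino]-2-oxoethyl}-6-methyl-4-oxohept-6-enoate
Product: 12 methyl (3R)-5-[methoxy(methyl)amino]-3-[2-(2-methylprop-2-en-1-yl)-1,3-dioxolan-2-yl]-5-oxopentanoate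
Conditions: Me3SiOCH2CH2OSiMe3, Me3SiOTf (cat.), CH2Cl2, −78 to −20 °C; pyridine quench
Reagents that add atoms: 1,2-bis(trimethylsilyloxy)ethane, C[Si](C)(C)OCCO[Si](C)(C)C
Why: Noyori ketalization under aprotic, low-temperature conditions, so the 1,1-disubstituted alkene should not move into conjugation and C7 should not epimerise.

Step 6
Reactants: 12 methyl (3R)-5-[methoxy(methyl)amino]-3-[2-(2-methylprop-2-en-1-yl)-1,3-dioxolan-2-yl]-5-oxopentanoate
Product: 14 methyl (3R)-5-[methoxy(methyl)amino]-3-{2-[(2E)-2-methyl-3-(phenylsulfonyl)prop-2-en-1-yl]-1,3-dioxolan-2-yl}-5-oxopentanoate, via tertiary iodo sulfone 13 (not isolated)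
Conditions: PhSO2Na, I2, EtOAc/H2O, rt, dark; then Et3N, MeCN, 0 °C to rt
Reagents that add atoms: sodium benzenesulfinate, [Na+].[O-]S(=O)c1ccccc1
Why: Iodosulfonylation–dehydroiodination: PhSO2I adds by a radical chain with sulfur on the terminal carbon, and Et3N removes the acidic α-sulfonyl proton anti to iodide. The sulfonyl group should end up trans to the bulky CH2–ketal substituent (E), and this is the only alkene in the molecule.

Step 7
Reactants: 14 methyl (3R)-5-[methoxy(methyl)amino]-3-{2-[(2E)-2-methyl-3-(phenylsulfonyl)prop-2-en-1-yl]-1,3-dioxolan-2-yl}-5-oxopentanoate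
Product: 15 methyl (3R)-3-{2-[(2E)-2-methyl-3-(phenylsulfonyl)prop-2-en-1-yl]-1,3-dioxolan-2-yl}-5-oxopentanoate
Conditions: Cp2Zr(H)Cl, THF, rt, 20 min; H2O work-up
Reagents that add atoms: none
Why: Chemoselective hydrozirconation-type reduction of the N-methoxy amide to the aldehyde through a stable zirconated hemiaminal; the methyl ester, the ketal and the electron-poor trisubstituted vinyl sulfone should not react in the short reaction time.

Step 8
Reactants: 15 methyl (3R)-3-{2-[(2E)-2-methyl-3-(phenylsulfonyl)prop-2-en-1-yl]-1,3-dioxolan-2-yl}-5-oxopentanoate; 16 3-(triphenylphosphoranylidene)butan-2-one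
Product: 17 methyl (3R,5E)-6-methyl-3-{2-[(2E)-2-methyl-3-(phenylsulfonyl)prop-2-en-1-yl]-1,3-dioxolan-2-yl}-7-oxooct-5-enoate
Conditions: toluene, 80 °C
Reagents that add atoms: none
Why: Wittig olefination with a stabilised α-branched ylide, which should give the E trisubstituted enone; the ylide is too weak a base to isomerise the vinyl sulfone.

Step 9
Reactants: 17 methyl (3R,5E)-6-methyl-3-{2-[(2E)-2-methyl-3-(phenylsulfonyl)prop-2-en-1-yl]-1,3-dioxolan-2-yl}-7-oxooct-5-enoate
Product: 18 methyl (3R,5E)-7-[(tert-butyldimethylsilyl)oxy]-6-methyl-3-{2-[(2E)-2-methyl-3-(phenylsulfonyl)prop-2-en-1-yl]-1,3-dioxolan-2-yl}octa-5,7-dienoate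
Conditions: t-BuMe2SiOTf, Et3N, CH2Cl2, −78 to 0 °C
Reagents that add atoms: tert-butyldimethylsilyl trifluoromethanesulfonate, CC(C)(C)[Si](C)(C)OS(=O)(=O)C(F)(F)F
Why: Kinetic silylation (soft enolisation) at the methyl group α′ to the enone carbonyl gives the cross-conjugated 2-silyloxydiene; Et3N is too weak to deprotonate γ to the sulfone.

Step 10
Reactants: 18 methyl (3R,5E)-7-[(tert-butyldimethylsilyl)oxy]-6-methyl-3-{2-[(2E)-2-methyl-3-(phenylsulfonyl)prop-2-en-1-yl]-1,3-dioxolan-2-yl}octa-5,7-dienoate
Product: 19 methyl (1R,5S,7R,10R)-3-[(tert-butyldimethylsilyl)oxy]-8,8-(ethylenedioxy)-1-(phenylsulfonyl)-13-noreudesm-3-en-12-oate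
Conditions: degassed toluene (0.005 M), BHT (cat.), silylated sealed tube, 180 °C
Reagents that add atoms: none
Why: A thermal, concerted, suprafacial [4+2] cycloaddition joins C1 to C2 and C5 to C10; the closest known reaction type is the type 1 intramolecular Diels–Alder reaction of 1,7,9-decatrienes that carry a 2-silyloxydiene and a terminally activated dienophile. Ring A is closed as the cycloadduct cyclohexene, whose new alkene is the C3=C4 enol ether, and ring B is closed in the same event as the fused six-membered ring through the four-atom tether C6–C9 in a chair. C1 relative to C10 follows from the E geometry of the vinyl sulfone, which is transferred suprafacially and leaves the sulfonyl group and the angular methyl cis (both β). C5 relative to C10 follows from the endo placement of the sulfone, with the methyl cis to it, under the diene; this puts the tether anti and gives the trans fusion (5α-H, 10β-methyl). The absolute sense of C5 and C10 is set by C7, whose CH2CO2Me arm sits equatorial on the tether chair and so selects one diene face. The step therefore needs endo over exo selectivity and one diene face, and the E sulfone and the equatorial preference of the C7 arm should secure them. The C8 ketal helps ring closure through the gem-disubstituent effect and carries no stereocentre that would compete for the axial site beside the C10 methyl. The tether forces the silyloxy-activated terminus C2 onto the sulfonyl-bearing C1, the electronically less favoured orientation, which is why heat and high dilution are needed.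

Step 11
Reactants: 19 methyl (1R,5S,7R,10R)-3-[(tert-butyldimethylsilyl)oxy]-8,8-(ethylenedioxy)-1-(phenylsulfonyl)-13-noreudesm-3-en-12-oate
Product: 20 methyl (5R,7R,10R)-3-[(tert-butyldimethylsilyl)oxy]-8,8-(ethylenedioxy)-13-noreudesm-3-en-12-oate
Conditions: SmI2, HMPA, THF, MeOH, −20 °C
Reagents that add atoms: none
Why: Reductive desulfonylation by single-electron transfer; the C1–S bond breaks and the C1 anion is protonated by methanol. Ester, ketal and silyl enol ether should survive these near-neutral conditions.

Step 12
Reactants: 20 methyl (5R,7R,10R)-3-[(tert-butyldimethylsilyl)oxy]-8,8-(ethylenedioxy)-13-noreudesm-3-en-12-oate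
Product: 21 methyl (7R,10R)-8,8-(ethylenedioxy)-3-oxo-13-noreudesm-4-en-12-oate
Conditions: Pd(OAc)2 (1.1 equiv), MeCN, 40 °C
Reagents that add atoms: none
Why: Saegusa–Ito oxidation: the regiodefined enol ether gives the C4 palladium enolate of divalent palladium and β-hydride elimination toward C5 gives the tetrasubstituted enone. Any exocyclic C4(15) isomer should converge on the same conjugated enone under the acid of step 13.

Step 13
Reactants: 21 methyl (7R,10R)-8,8-(ethylenedioxy)-3-oxo-13-noreudesm-4-en-12-oate
Product: 22 methyl (7R,10R)-3,8-dioxo-13-noreudesm-4-en-12-oate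
Conditions: 1 M HCl, THF, rt
Reagents that add atoms: water, O
Why: Acid-catalysed ketal hydrolysis; the methyl ester is stable to dilute acid at room temperature, and the equatorial C7 arm is the thermodynamic epimer beside the new ketone.

Step 14
Reactants: 22 methyl (7R,10R)-3,8-dioxo-13-noreudesm-4-en-12-oate
Product: 24 (3S,7R,8R,10R)-3-hydroxy-13-noreudesm-4-en-12,8-olide, via dihydroxy ester 23 (not isolated)
Conditions: NaBH4, CeCl3·7H2O, MeOH, −78 to 0 °C; then rt (DBU cat., CH2Cl2 if lactonisation is incomplete)
Reagents that add atoms: none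
Why: Luche reduction of both carbonyls: hydride should add to C3 axially from the α face to give the equatorial 3β-alcohol. At C8 the axial β approach is blocked by the 1,3-diaxial C10 methyl, so hydride should add from the α face and give the axial 8β-alcohol, which is cis to the C7 arm and lactonises onto the methyl ester.

Step 15
Reactants: 24 (3S,7R,8R,10R)-3-hydroxy-13-noreudesm-4-en-12,8-olide
Product: 26 (3S,7R,8R,10R)-13-(dimethylamino)-3-hydroxyeudesm-4-en-12,8-olide, via dilithium alkoxide enolate 25 (not isolated)
Conditions: LiN(i-Pr)2 (2.3 equiv), THF, −78 °C; then CH2=NMe2+ I−, −78 °C to rt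
Reagents that add atoms: dimethylmethyleneiminium iodide, C=[N+](C)C.[I-]
Why: Mannich aminomethylation of the lactone enolate, formed after the alkoxide; no ketone is present to compete. The amine is kept as a masked methylene so that no Michael acceptor meets hydroxide in step 16, and the C11 configuration is irrelevant.

Step 16
Reactants: 26 (3S,7R,8R,10R)-13-(dimethylamino)-3-hydroxyeudesm-4-en-12,8-olide
Product: 29 methyl (3S,7R,8R,10R)-3,8-dihydroxyeudesma-4,11(13)-dien-12-oate, via potassium carboxylate 27 (not isolated), via trimethylammonium iodide 28 (not isolated)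
Conditions: KOH, MeOH/H2O, rt; evaporate; then MeI, KHCO3, DMF, rt
Reagents that add atoms: potassium hydroxide, [K+].[OH-]; iodomethane, CI
Why: Saponification of the lactone, O-alkylation of the carboxylate and exhaustive N-methylation, then Hofmann-type E1cB loss of trimethylamine to give the acrylate. No acid is used, so the 8β-hydroxy ester should not be driven back to the lactone.

Step 17
Reactants: 29 methyl (3S,7R,8R,10R)-3,8-dihydroxyeudesma-4,11(13)-dien-12-oate
Product: 30 methyl (3S,7R,8R,10R)-8-hydroxy-3-(isobutyryloxy)eudesma-4,11(13)-dien-12-oate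
Conditions: (i-PrCO)2O (1.1 equiv), DMAP (cat.), Et3N, CH2Cl2, −20 to 0 °C
Reagents that add atoms: 2-methylpropanoic anhydride, CC(C)C(=O)OC(=O)C(C)C
Why: Site-selective DMAP-catalysed acylation: the equatorial allylic 3β-hydroxyl should react much faster than the axial 8β-hydroxyl, which is 1,3-diaxial to the C10 methyl; the branched anhydride widens the difference.

Step 18
Reactants: 30 methyl (3S,7R,8R,10R)-8-hydroxy-3-(isobutyryloxy)eudesma-4,11(13)-dien-12-oate
Product: 31 methyl (3S,7R,8R,10R)-8-acetoxy-3-(isobutyryloxy)eudesma-4,11(13)-dien-12-oate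
Conditions: Ac2O, DMAP, pyridine, rt
Reagents that add atoms: acetic anhydride, CC(=O)OC(C)=O
Why: DMAP-catalysed acetylation of the remaining hindered axial alcohol under non-acidic conditions; acetylation also removes the path back to the lactone.

Step 19
Reactants: 31 methyl (3S,7R,8R,10R)-8-acetoxy-3-(isobutyryloxy)eudesma-4,11(13)-dien-12-oate
Product: 32 methyl (3S,5S,7R,8R,10R)-8-acetoxy-5-hydroperoxy-3-(isobutyryloxy)eudesma-4(15),11(13)-dien-12-oate
Conditions: O2, hν (visible), tetraphenylporphyrin (cat.), CH2Cl2, −20 °C
Reagents that add atoms: dioxygen, O=O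
Why: Schenck ene reaction of singlet oxygen with the tetrasubstituted C4=C5 alkene: attack on the α face, anti to the angular methyl and the 3β-acyloxy group, with abstraction of a C15 hydrogen geminal to the acyloxy-bearing carbon, should place the hydroperoxide at C5α and the alkene at C4(15). The electron-poor acrylate does not react with singlet oxygen.

## Compound list

1 | (R)-4-benzyloxazolidin-2-one | O=C1N[C@H](Cc2ccccc2)CO1 | starting material
2 | methyl 4-chloro-4-oxobutanoate | COC(=O)CCC(Cl)=O | starting material
3 | methyl 4-[(4R)-4-benzyl-2-oxooxazolidin-3-yl]-4-oxobutanoate | COC(=O)CCC(=O)N1[C@H](Cc2ccccc2)COC1=O | intermediate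
4 | 2-bromo-N-methoxy-N-methylacetamide | CON(C)C(=O)CBr | starting material
5 | sodium Z-enolate of 3 (not isolated) | COC(=O)C/C=C(\[O-])N1[C@H](Cc2ccccc2)COC1=O.[Na+] | intermediate
6 | methyl (3R)-3-{[(4R)-4-benzyl-2-oxooxazolidin-3-yl]carbonyl}-5-[methoxy(methyl)amino]-5-oxopentanoate | CON(C)C(=O)C[C@H](CC(=O)OC)C(=O)N1[C@H](Cc2ccccc2)COC1=O | intermediate
7 | lithium (2R)-2-(2-methoxy-2-oxoethyl)-4-[methoxy(methyl)amino]-4-oxobutaneperoxoate (not isolated) | CON(C)C(=O)C[C@H](CC(=O)OC)C(=O)O[O-].[Li+] | intermediate
8 | (2R)-2-(2-methoxy-2-oxoethyl)-4-[methoxy(methyl)amino]-4-oxobutanoic acid | CON(C)C(=O)C[C@H](CC(=O)OC)C(=O)O | intermediate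
9 | trimethyl(2-methylprop-2-en-1-yl)silane | C=C(C)C[Si](C)(C)C | starting material
10 | methyl (3R)-3-(chlorocarbonyl)-5-[methoxy(methyl)amino]-5-oxopentanoate (not isolated) | CON(C)C(=O)C[C@H](CC(=O)OC)C(Cl)=O | intermediate
11 | methyl (3R)-3-{2-[methoxy(methyl)amino]-2-oxoethyl}-6-methyl-4-oxohept-6-enoate | CON(C)C(=O)C[C@H](CC(=O)OC)C(=O)CC(C)=C | intermediate
12 | methyl (3R)-5-[methoxy(methyl)amino]-3-[2-(2-methylprop-2-en-1-yl)-1,3-dioxolan-2-yl]-5-oxopentanoate | CON(C)C(=O)C[C@H](CC(=O)OC)C1(CC(C)=C)OCCO1 | intermediate
13 | methyl (3R)-3-{2-[2-iodo-2-methyl-3-(phenylsulfonyl)propyl]-1,3-dioxolan-2-yl}-5-[methoxy(methyl)amino]-5-oxopentanoate, both C–I epimers (not isolated) | CON(C)C(=O)C[C@H](CC(=O)OC)C1(CC(C)(I)CS(=O)(=O)c2ccccc2)OCCO1 | intermediate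
14 | methyl (3R)-5-[methoxy(methyl)amino]-3-{2-[(2E)-2-methyl-3-(phenylsulfonyl)prop-2-en-1-yl]-1,3-dioxolan-2-yl}-5-oxopentanoate | CON(C)C(=O)C[C@H](CC(=O)OC)C1(C/C(C)=C/S(=O)(=O)c2ccccc2)OCCO1 | intermediate
15 | methyl (3R)-3-{2-[(2E)-2-methyl-3-(phenylsulfonyl)prop-2-en-1-yl]-1,3-dioxolan-2-yl}-5-oxopentanoate | O=CC[C@H](CC(=O)OC)C1(C/C(C)=C/S(=O)(=O)c2ccccc2)OCCO1 | intermediate
16 | 3-(triphenylphosphoranylidene)butan-2-one | CC(=O)C(C)=P(c1ccccc1)(c1ccccc1)c1ccccc1 | starting material
17 | methyl (3R,5E)-6-methyl-3-{2-[(2E)-2-methyl-3-(phenylsulfonyl)prop-2-en-1-yl]-1,3-dioxolan-2-yl}-7-oxooct-5-enoate | CC(=O)/C(C)=C/C[C@H](CC(=O)OC)C1(C/C(C)=C/S(=O)(=O)c2ccccc2)OCCO1 | intermediate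
18 | methyl (3R,5E)-7-[(tert-butyldimethylsilyl)oxy]-6-methyl-3-{2-[(2E)-2-methyl-3-(phenylsulfonyl)prop-2-en-1-yl]-1,3-dioxolan-2-yl}octa-5,7-dienoate (key-step precursor) | C=C(O[Si](C)(C)C(C)(C)C)/C(C)=C/C[C@H](CC(=O)OC)C1(OCCO1)C/C(C)=C/S(=O)(=O)c1ccccc1 | intermediate
19 | methyl (1R,5S,7R,10R)-3-[(tert-butyldimethylsilyl)oxy]-8,8-(ethylenedioxy)-1-(phenylsulfonyl)-13-noreudesm-3-en-12-oate; trans-fused; 1β-sulfonyl; 5α-H; 7β-CH2CO2Me; 10β-methyl (key-step product) | COC(=O)C[C@H]1C[C@H]2C(C)=C(O[Si](C)(C)C(C)(C)C)C[C@@H](S(=O)(=O)c3ccccc3)[C@]2(C)CC14OCCO4 | intermediate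
20 | methyl (5R,7R,10R)-3-[(tert-butyldimethylsilyl)oxy]-8,8-(ethylenedioxy)-13-noreudesm-3-en-12-oate | COC(=O)C[C@H]1C[C@H]2C(C)=C(O[Si](C)(C)C(C)(C)C)CC[C@]2(C)CC13OCCO3 | intermediate
21 | methyl (7R,10R)-8,8-(ethylenedioxy)-3-oxo-13-noreudesm-4-en-12-oate | COC(=O)C[C@H]1CC2=C(C)C(=O)CC[C@]2(C)CC13OCCO3 | intermediate
22 | methyl (7R,10R)-3,8-dioxo-13-noreudesm-4-en-12-oate | COC(=O)C[C@H]1CC2=C(C)C(=O)CC[C@]2(C)CC1=O | intermediate
23 | methyl (3S,7R,8R,10R)-3,8-dihydroxy-13-noreudesm-4-en-12-oate (not isolated) | COC(=O)C[C@H]1CC2=C(C)[C@@H](O)CC[C@]2(C)C[C@H]1O | intermediate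
24 | (3S,7R,8R,10R)-3-hydroxy-13-noreudesm-4-en-12,8-olide; 3β-hydroxy; cis-fused 8β,12-lactone | O=C1C[C@H]2CC3=C(C)[C@@H](O)CC[C@]3(C)C[C@H]2O1 | intermediate
25 | dilithium 3-alkoxide lactone enolate of 24 (not isolated) | [Li+].[Li+].[O-]C1=C[C@H]2CC3=C(C)[C@@H]([O-])CC[C@]3(C)C[C@H]2O1 | intermediate
26 | (3S,7R,8R,10R)-13-(dimethylamino)-3-hydroxyeudesm-4-en-12,8-olide, C11 epimers | O=C1C(CN(C)C)[C@H]2CC3=C(C)[C@@H](O)CC[C@]3(C)C[C@H]2O1 | intermediate
27 | potassium (3S,7R,8R,10R)-13-(dimethylamino)-3,8-dihydroxyeudesm-4-en-12-oate (not isolated) | CN(C)CC(C(=O)[O-])[C@H]1CC2=C(C)[C@@H](O)CC[C@]2(C)C[C@H]1O.[K+] | intermediate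
28 | [(3S,7R,8R,10R)-3,8-dihydroxy-12-methoxy-12-oxoeudesm-4-en-13-yl]trimethylammonium iodide (not isolated) | C[N+](C)(C)CC(C(=O)OC)[C@H]1CC2=C(C)[C@@H](O)CC[C@]2(C)C[C@H]1O.[I-] | intermediate
29 | methyl (3S,7R,8R,10R)-3,8-dihydroxyeudesma-4,11(13)-dien-12-oate | C=C(C(=O)OC)[C@H]1CC2=C(C)[C@@H](O)CC[C@]2(C)C[C@H]1O | intermediate
30 | methyl (3S,7R,8R,10R)-8-hydroxy-3-(isobutyryloxy)eudesma-4,11(13)-dien-12-oate | C=C(C(=O)OC)[C@H]1CC2=C(C)[C@@H](OC(=O)C(C)C)CC[C@]2(C)C[C@H]1O | intermediate
31 | methyl (3S,7R,8R,10R)-8-acetoxy-3-(isobutyryloxy)eudesma-4,11(13)-dien-12-oate | C=C(C(=O)OC)[C@H]1CC2=C(C)[C@@H](OC(=O)C(C)C)CC[C@]2(C)C[C@H]1OC(C)=O | intermediate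
32 | methyl (3S,5S,7R,8R,10R)-8-acetoxy-5-hydroperoxy-3-(isobutyryloxy)eudesma-4(15),11(13)-dien-12-oate | C=C(C(=O)OC)[C@H]1C[C@@]2(OO)C(=C)[C@@H](OC(=O)C(C)C)CC[C@]2(C)C[C@H]1OC(C)=O | target

## Step count and least certain steps

Total: 19 steps. Longest linear sequence: 19 steps (the route is linear; 1, 2, 4, 9 and 16 are bought).

Step 10 (key step). The most likely failure is loss of the silyloxydiene (desilylation, hydrogen shifts) during a slow cycloaddition, because the tether enforces the electronically less favoured orientation. Erosion of endo selectivity toward the cis-fused adduct is the second risk. The fallback sets out from 17 and forms the more electron-rich 2-aminodiene in situ with pyrrolidine (amine-mediated Diels–Alder reaction of an enone), so that the same two bonds close at lower temperature. Hydrolysis would give methyl 8,8-(ethylenedioxy)-3-oxo-1β-(phenylsulfonyl)-13-noreudesman-12-oate F1. DBU would eliminate benzenesulfinate to the 1-en-3-one F2. Dehydrogenation toward C4, the only α side left (silyl dienol ether and Pd(OAc)2, or 2-iodoxybenzoic acid), would give the 1,4-dien-3-one F3. Selective hydrogenation of the disubstituted C1=C2 alkene with (Ph3P)3RhCl and H2 would come back to the route at 21.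

Step 19. The most likely failure is hydrogen abstraction from C6 in place of C15, which puts the hydroperoxide on C4, together with partial attack on the β face and decay of the hydroperoxide. The fallback sets out from 31. Epoxidation with mCPBA on the α face would give the 4α,5α-epoxide F4. Homolytic opening with the trivalent titanium reagent Cp2TiCl (from Cp2TiCl2 and Mn), with hydrogen loss from the C15 methyl, would give the 5α-hydroxy-4(15)-ene F5. Acid-catalysed perhydrolysis of this tertiary allylic alcohol (50% H2O2, H2SO4 cat., Et2O, 0 °C) would come back to the route at 32.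

Step 6. The most likely failure is formation of the Z isomer and base-induced migration of the double bond to allyl sulfones, because the two substituents on C10 differ only moderately in size. The fallback sets out from 12. Ozonolysis (O3, then Me2S) would give the methyl ketone F6. Horner–Wadsworth–Emmons olefination with diethyl [(phenylsulfonyl)methyl]phosphonate (LiCl, DBU) would come back to the route at 14, with the geometry set in a carbonyl olefination.

Step 4. The most likely failure is participation of the neighbouring N-methoxy amide in the acid chloride and Lewis-acid-induced conjugation of the β,γ-unsaturated ketone. The fallback sets out from 8. 2,2′-Dipyridyl disulfide and PPh3 would give the S-(pyridin-2-yl) thioester F7. 2-Methylallylmagnesium chloride at −78 °C (2-pyridyl thioester ketone synthesis, in which the chelating thioester reacts before ester and amide) would come back to the route at 11.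

Step 17. The most likely failure is incomplete discrimination between the two hydroxyls and relactonisation of the free 8β-hydroxy ester while the acylation is slow. The fallback sets out from 29. Exhaustive acetylation (Ac2O, DMAP) would give the 3β,8β-diacetate F8 and remove the free C8 hydroxyl at once. Regioselective hydrolysis of the unhindered equatorial 3-acetate with Candida antarctica lipase B would give the 3β-hydroxy 8β-acetate F9. Isobutyrylation ((i-PrCO)2O, DMAP) would come back to the route at 31.

## Further compounds

F1 | step 10 | methyl 8,8-(ethylenedioxy)-3-oxo-1β-(phenylsulfonyl)-13-noreudesman-12-oate (5α-H; 7β arm; 10β-methyl; C4 epimers) | COC(=O)C[C@H]1C[C@H]2C(C)C(=O)C[C@@H](S(=O)(=O)c3ccccc3)[C@]2(C)CC14OCCO4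
F2 | step 10 | methyl 8,8-(ethylenedioxy)-3-oxo-13-noreudesm-1-en-12-oate (5α-H; 7β arm; 10β-methyl; C4 epimers) | COC(=O)C[C@H]1C[C@H]2C(C)C(=O)C=C[C@]2(C)CC13OCCO3
F3 | step 10 | methyl 8,8-(ethylenedioxy)-3-oxo-13-noreudesma-1,4-dien-12-oate (7β arm; 10β-methyl) | COC(=O)C[C@H]1CC2=C(C)C(=O)C=C[C@]2(C)CC13OCCO3
F4 | step 19 | methyl 8β-acetoxy-4α,5α-epoxy-3β-(isobutyryloxy)eudesm-11(13)-en-12-oate | C=C(C(=O)OC)[C@H]1C[C@@]2(O3)[C@@]3(C)[C@@H](OC(=O)C(C)C)CC[C@]2(C)C[C@H]1OC(C)=O
F5 | step 19 | methyl 8β-acetoxy-5α-hydroxy-3β-(isobutyryloxy)eudesma-4(15),11(13)-dien-12-oate | C=C(C(=O)OC)[C@H]1C[C@@]2(O)C(=C)[C@@H](OC(=O)C(C)C)CC[C@]2(C)C[C@H]1OC(C)=O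
F6 | step 6 | methyl (3R)-5-[methoxy(methyl)amino]-5-oxo-3-[2-(2-oxopropyl)-1,3-dioxolan-2-yl]pentanoate | CON(C)C(=O)C[C@H](CC(=O)OC)C1(CC(C)=O)OCCO1
F7 | step 4 | methyl (3R)-5-[methoxy(methyl)amino]-5-oxo-3-[(pyridin-2-ylsulfanyl)carbonyl]pentanoate | CON(C)C(=O)C[C@H](CC(=O)OC)C(=O)Sc1ccccn1
F8 | step 17 | methyl 3β,8β-diacetoxyeudesma-4,11(13)-dien-12-oate | C=C(C(=O)OC)[C@H]1CC2=C(C)[C@@H](OC(C)=O)CC[C@]2(C)C[C@H]1OC(C)=O
F9 | step 17 | methyl 8β-acetoxy-3β-hydroxyeudesma-4,11(13)-dien-12-oate | C=C(C(=O)OC)[C@H]1CC2=C(C)[C@@H](O)CC[C@]2(C)C[C@H]1OC(C)=O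
A1 | alternative 1 | 5-{[2-(bromomethyl)-1,3-dimethyl-4-oxocyclohex-2-en-1-yl]methyl}-3-[(phenylsulfanyl)methyl]furan-2(5H)-one (8β-O; 10β-methyl) | BrCC1=C(C)C(=O)CC[C@]1(C)C[C@@H]1C=C(CSc2ccccc2)C(=O)O1
A2 | alternative 1 | 3-oxoeudesma-4,11(13)-dien-8β,12-olide | C=C1[C@H]2CC3=C(C)C(=O)CC[C@]3(C)C[C@H]2OC1=O
A3 | alternative 2 | methyl 3-[(3-hydroxy-2,6-dimethylphenyl)methyl]-4-methoxypent-4-enoate (configuration at C7 as in 22) | COC(=O)C[C@@H](Cc1c(C)ccc(O)c1C)C(=C)OC
A4 | alternative 2 | methyl 8,8-dimethoxy-3-oxo-13-noreudesma-1,4-dien-12-oate (7β arm; 10β-methyl) | COC(=O)C[C@H]1CC2=C(C)C(=O)C=C[C@]2(C)CC1(OC)OC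
A5 | alternative 3 | methyl (1(10)E,4E)-8β-acetoxy-3β-(isobutyryloxy)germacra-1(10),4,11(13)-trien-12-oate | C=C(C(=O)OC)[C@H]1C/C=C(\C)[C@@H](OC(=O)C(C)C)CC/C=C(\C)C[C@H]1OC(C)=O
A6 | alternative 3 | methyl 8β-acetoxy-3β-(isobutyryloxy)eudesma-4,11(13)-dien-12-oate (identical with 31) | C=C(C(=O)OC)[C@H]1CC2=C(C)[C@@H](OC(=O)C(C)C)CC[C@]2(C)C[C@H]1OC(C)=O
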